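Leave the flasks shut until 30 h. The grey run is still climbing late: it gains 3.7 percentage points between 15.0 h and 30.0 h, more than the scatter of a reading.

| flask | substrate | partner | remark | time |
|---|---|---|---|---|
| violet | 0.10 M | 0.069 M | run made earlier |  |
| amber | 0.10 M | 0.19 M | run made earlier |  |
| grey | 0.10 M | 0.36 M | run made earlier |  |
| Sunday's | 0.10 M | 0.0800 M |  | 30 h |
| Tuesday's | 0.10 M | 0.200 M |  | 30 h |
| Saturday's | 0.10 M | 0.400 M |  | 30 h |

| run | time / h | mono adduct / % |
|---|---|---|
| violet | 2.50 | 4.2 |
| violet | 8.00 | 11.5 |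
| violet | 15.0 | 14.3 |
| violet | 20.0 | 16.1 |
| violet | 30.0 | 16.5 |
| amber | 6.00 | 21.4 |
| amber | 12.0 | 28.2 |
| amber | 20.0 | 33.1 |
| amber | 25.0 | 31.8 |
| amber | 30.0 | 34.7 |
| grey | 2.50 | 19.6 |
| grey | 5.00 | 31.2 |
| grey | 8.00 | 38.3 |
| grey | 15.0 | 43.6 |
| grey | 30.0 | 47.3 |

(scatter of a reading: 1 percentage point)

- what was read earlier has a scatter of 1 percentage point, one standard deviation
- a reading or a percentage of mono adduct counts all its forms, free or not

1. amount of mono adduct at the end, in percent of the substrate charged, for each flask in turn (Sunday's, Tuesday's, Saturday's)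

I carry one number from run to run, the end odds per molar of partner: the last reading of mono adduct, divided by the part of the substrate that is not mono adduct, divided by [partner] as charged. Amber reads 2.80 L mol⁻¹, violet 2.86 L mol⁻¹ and grey 2.49 L mol⁻¹, so the number is nearly constant but sags at grey's charge.

When you come, I expect 18.3% in Sunday's flask and 35.9% in Tuesday's, both at amber's odds. For Saturday's I take grey's odds, the nearer charge, and expect 49.9%.

The forecast, close to mine but not the same, gives 18.4%, 35.2% and 49.8%, on this ground: “K drifts down with partner, beyond what scatter alone comfortably explains”.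

The flasks give 17.9%, 35.5% and 47.3%, so the odds are 2.73 L mol⁻¹ in Sunday's, 2.75 L mol⁻¹ in Tuesday's and 2.24 L mol⁻¹ in Saturday's.

    substrate + partner → mono adduct (k = 0.320 L mol⁻¹ h⁻¹)
    substrate + partner → other mono adduct (k = 0.110 L mol⁻¹ h⁻¹)
    partner + mono adduct → bis adduct (k = 0.0840 L mol⁻¹ h⁻¹)
    partner + other mono adduct → bis adduct (k = 0.110 L mol⁻¹ h⁻¹)
    2 substrate → homo dimer (k = 0.0680 L mol⁻¹ h⁻¹)
    partner → decomposed reagent (k = 0.0690 h⁻¹)
    crystals ⇌ mono adduct, rate k7*(cs7 - [mono adduct]) while solid is left; crystals form when [mono adduct] > cs7 (solubility = 0.0860 M, k = 0.190 h⁻¹)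

At 6.32 h in Sunday's flask, partner goes to decomposed reagent 2.7 times as fast as it goes into mono adduct. At 30.0 h, Sunday's partner, the limiting reagent by charge, stands at 4.9% of its charge, while 55% of the substrate is still there.

The numbers in the tables were generated by integration on assumed constants, noise included.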